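## Retrosynthetic overview
1. C4–C4a (Friedel–Crafts): rings A and B are bought as phloroglucinol 1 and 3-bromo-4-hydroxyphenylacetic acid 2. They are joined to give the open-chain bromo-deoxybenzoin 3.
2. Key disconnection, both heterocycles at once. The chromone C2 goes back to DMF dimethyl acetal 4. The O–C2 and C3–C3a bonds of the dihydrofuran go back to isoprene 5 and the o-bromophenol unit, through an enantioselective [3+2] Heck/Tsuji–Trost heteroannulation that sets C2 as R.
3. Ring order in that single flask: ring C first (enaminone 6 → 3'-bromogenistein 7), ring D second, giving the isopropenyl-dihydrobenzofuran 8.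
4. Last disconnection: the tertiary C–OH of target 9 comes from the isopropenyl group of 8 by Markovnikov hydration. No protecting groups are used.

Assumption: 2 is taken as a catalogue chemical; ring letters are A (phloroglucinol ring), C (pyranone), B (3-aryl ring) and D (dihydrofuran); the ligand enantiomer that gives R is fixed by a calibration run on 3-bromo-4-hydroxyacetophenone, whose product tremetone has a known absolute configuration.

## Route

Step 1
Reactants: 1 phloroglucinol (benzene-1,3,5-triol); 2 3-bromo-4-hydroxyphenylacetic acid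
Product: 3 2-(3-bromo-4-hydroxyphenyl)-1-(2,4,6-trihydroxyphenyl)ethan-1-one
Conditions: BF3·OEt2 (neat, solvent and promoter), 85 °C, 2 h; then cold aq. NaOAc
Reagents that add atoms: none
Why: Friedel–Crafts C-acylation (the BF3 variant of the Hoesch deoxybenzoin synthesis): BF3 turns the acid into an acylium-type donor, the threefold-activated symmetric ring of 1 is attacked at any of its equivalent CH positions, the boron-chelated ketone formed is too deactivated for a second acylation, the bromophenol ring of 2 is far less nucleophilic than 1, and no stereocentre is involved.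

Step 2
Reactants: 3 2-(3-bromo-4-hydroxyphenyl)-1-(2,4,6-trihydroxyphenyl)ethan-1-one; 4 N,N-dimethylformamide dimethyl acetal; 5 isoprene (2-methylbuta-1,3-diene)
Product: 8 5,7-dihydroxy-3-[(2R)-2-(prop-1-en-2-yl)-2,3-dihydro-1-benzofuran-5-yl]-4H-chromen-4-one, via enaminone 6 (not isolated), via 3'-bromogenistein 7 (not isolated)
Conditions: (a) 4 (1.3 equiv), 1,4-dioxane/DMF 4:1, 70 °C, 1.5 h, N2 sweep; (b) same flask, Pd2(dba)3 (2.5 mol %), TY-Phos (chiral tert-butanesulfinamide monophosphine, R-selective enantiomer, 6 mol %), Cs2CO3 (3.5 equiv), 5 (5 equiv), sealed, 70 °C, 16 h; then aq. citric acid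
Reagents that add atoms: N,N-dimethylformamide dimethyl acetal COC(OC)N(C)C; isoprene C=CC(C)=C
Why: Proposed new method: the amide acetal condenses at the acidic CH2 of 3 to give enaminone 6, whose ortho-OH adds to the β-carbon and expels Me2NH to close ring C (7); once the liberated Me2NH, which would otherwise intercept the π-allyl complex, has been swept out, zerovalent palladium inserts into the C–Br bond of 7 and the aryl-palladium species adds to the unsubstituted vinyl CH2 of isoprene; the ligand decides which face of the resulting 2-methyl-π-allyl unit carries the metal (face-selective insertion, corrected by η3–η1–η3 equilibration through its CH2 terminus), and the neighbouring phenoxide attacks 5-exo, anti to palladium, so that ring D closes and the dihydrofuran C2 is set as R in the C–O bond-forming event; the closest known reaction types are the DMF-acetal isoflavone synthesis and the asymmetric Heck/Tsuji–Trost (Larock-type) heteroannulation of o-bromophenols with 1,3-dienes, and what is new is running both in one flask on an unprotected triphenol.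

Step 3
Reactants: 8 5,7-dihydroxy-3-[(2R)-2-(prop-1-en-2-yl)-2,3-dihydro-1-benzofuran-5-yl]-4H-chromen-4-one
Product: 9 5,7-dihydroxy-3-[(2R)-2-(2-hydroxypropan-2-yl)-2,3-dihydro-1-benzofuran-5-yl]-4H-chromen-4-one
Conditions: Co(acac)2 (20 mol %), PhSiH3 (3 equiv), O2 (1 atm), THF, 0 °C to rt
Reagents that add atoms: dioxygen O=O
Why: Mukaiyama hydration (cobalt-hydride hydrogen-atom transfer): the hydride formed from Co(acac)2 and PhSiH3 gives H• to the CH2 terminus of the unhindered, electron-neutral 1,1-disubstituted alkene in preference to the trisubstituted, electron-poor chromone C2=C3 bond, the tertiary radical is caught by O2 faster than it can expel the β-aryloxy group, the cobalt peroxide is reduced by more silane to the tertiary alcohol, and since no bond at the dihydrofuran C2 is broken the R configuration (same CIP order O > carbon substituent > CH2 > H) is carried over unchanged.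

## Compound list
1 | phloroglucinol | Oc1cc(O)cc(O)c1 | starting material
2 | 3-bromo-4-hydroxyphenylacetic acid | OC(=O)Cc1ccc(O)c(Br)c1 | starting material
3 | 2-(3-bromo-4-hydroxyphenyl)-1-(2,4,6-trihydroxyphenyl)ethan-1-one | O=C(Cc1ccc(O)c(Br)c1)c1c(O)cc(O)cc1O | intermediate
4 | N,N-dimethylformamide dimethyl acetal | COC(OC)N(C)C | starting material
5 | isoprene | C=CC(C)=C | starting material
6 | 2-(3-bromo-4-hydroxyphenyl)-3-(dimethylamino)-1-(2,4,6-trihydroxyphenyl)prop-2-en-1-one (enaminone, alkene geometry not fixed, not isolated) | CN(C)C=C(C(=O)c1c(O)cc(O)cc1O)c1ccc(O)c(Br)c1 | intermediate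
7 | 3-(3-bromo-4-hydroxyphenyl)-5,7-dihydroxy-4H-chromen-4-one (3'-bromogenistein, not isolated) | O=c1c(-c2ccc(O)c(Br)c2)coc2cc(O)cc(O)c12 | intermediate
8 | 5,7-dihydroxy-3-[(2R)-2-(prop-1-en-2-yl)-2,3-dihydro-1-benzofuran-5-yl]-4H-chromen-4-one | C=C(C)[C@H]1Cc2cc(-c3coc4cc(O)cc(O)c4c3=O)ccc2O1 | intermediate
9 | 5,7-dihydroxy-3-[(2R)-2-(2-hydroxypropan-2-yl)-2,3-dihydro-1-benzofuran-5-yl]-4H-chromen-4-one | CC(C)(O)[C@H]1Cc2cc(-c3coc4cc(O)cc(O)c4c3=O)ccc2O1 | target

## Step count and risks
Total step count: 3. Longest linear sequence: 3 (1/2 → 3 → 8 → 9).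

**Most likely to fail: step 2.**
- Risks: low ee in the polar medium needed to dissolve the phenoxide salts; O-allylation or isoprene telomerisation by the ring A phenoxides; and re-ionisation of the allylic aryl ether 8 by zerovalent palladium.
- Fallback: ring D is built by prenyl/epoxide logic instead.
- It sets out from 7, isolated after stage (a) by dilution with water.
- Linear-selective Suzuki–Miyaura coupling of 7 with 3-methylbut-2-enylboronic acid pinacol ester (Pd(OAc)2, a biaryl monophosphine tuned for the linear product, K3PO4, THF/H2O) gives isowighteone F1.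
- TBSCl/imidazole caps the 7-OH and 4'-OH, while the chelated 5-OH stays free, and gives the bis-silyl ether F2.
- Epoxidation follows with KHSO5 (as 2KHSO5·KHSO4·K2SO4, K2CO3 buffer, MeCN/dimethoxymethane, 0 °C). The catalyst is 1,2:4,5-di-O-isopropylidene-β-L-erythro-2,3-hexodiulo-2,6-pyranose, the enantiomer of the fructose-derived Shi ketone. This gives the (S)-epoxide F3.
- Bu4NF then frees the 4'-phenoxide, which opens the epoxide 5-exo at the secondary carbon with inversion to R.
- The fallback comes back to the route at 9, so 8 and step 3 are bypassed.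

**Second: step 3.**
- Risks: radical quenching by the phenols; binding of cobalt by the 5-hydroxy-4-keto unit; and hydrogen-atom transfer to the chromone double bond.
- Fallback: the polar alternative, oxymercuration–demercuration, which sets out from 8.
- Hg(OAc)2 in THF/H2O adds OH and HgOAc in the Markovnikov sense and gives the β-hydroxyalkylmercury acetate F4. It is a mixture at the new carbinol carbon, which vanishes in the next operation.
- Any aryl–mercury bonds formed on ring A are cleaved in that same operation.
- NaBH4 in aq. NaOH at 0 °C replaces mercury by hydrogen, and the fallback comes back to the route at 9.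

**Third: step 1.**
- Risks: tar or diacylation in hot BF3·OEt2.
- Fallback: a Houben–Hoesch reaction through a nitrilium electrophile, which sets out from 1.
- Bought (3-bromo-4-hydroxyphenyl)acetonitrile F5 is used with dry HCl and ZnCl2 in Et2O at 0 °C. This precipitates the ketiminium chloride F6.
- Hydrolysis of that salt in boiling water comes back to the route at 3.

## Further compounds
F1 | step 2 | isowighteone (3'-prenylgenistein) | CC(C)=CCc1cc(-c2coc3cc(O)cc(O)c3c2=O)ccc1O
F2 | step 2 | 7,4'-bis-O-(tert-butyldimethylsilyl)isowighteone | CC(C)=CCc1cc(-c2coc3cc(O[Si](C)(C)C(C)(C)C)cc(O)c3c2=O)ccc1O[Si](C)(C)C(C)(C)C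
F3 | step 2 | 7,4'-bis-O-(tert-butyldimethylsilyl)-3'-{[(2S)-3,3-dimethyloxiran-2-yl]methyl}genistein | CC1(C)O[C@H]1Cc2cc(-c3coc4cc(O[Si](C)(C)C(C)(C)C)cc(O)c4c3=O)ccc2O[Si](C)(C)C(C)(C)C
F4 | step 3 | {2-hydroxy-2-[(2R)-5-(5,7-dihydroxy-4-oxo-4H-chromen-3-yl)-2,3-dihydro-1-benzofuran-2-yl]propyl}mercury acetate (mixture at the carbinol carbon) | CC(O)(C[Hg]OC(C)=O)[C@H]1Cc2cc(-c3coc4cc(O)cc(O)c4c3=O)ccc2O1
F5 | step 1 | (3-bromo-4-hydroxyphenyl)acetonitrile | N#CCc1ccc(O)c(Br)c1
F6 | step 1 | 2-(3-bromo-4-hydroxyphenyl)-1-(2,4,6-trihydroxyphenyl)ethan-1-iminium chloride | [Cl-].[NH2+]=C(Cc1ccc(O)c(Br)c1)c1c(O)cc(O)cc1O
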